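## Analysis of the target

Carbon numbering used throughout: ring C is C1(O‑tiglate)–C2–C3(Me)–C9–C13, the cyclobutane is C3–C4–C8–C9, ring A is C4–C5(OAc)–C6–C7(Me,OH)–C8, and the lactone is C9–O10–C11(=O)–C12(CH2OAc)=C13.

The target 22 is a C15 tetracycle: a cyclobutane with a cyclopentane fused to each of two opposite edges (linear 5‑4‑5) and an α,β‑unsaturated γ‑lactone fused to ring C across C9–C13. It has seven stereocentres (C1, C3, C4, C5, C7, C8, C9); C3 (methyl) and C9 (lactone oxygen) are quaternary and adjacent on the four‑membered ring. Rings A and C lie on the same face of the cyclobutane (cis‑syn‑cis), with the C3 methyl and O10 on the other face. On ring A the C5 acetate and the C7 hydroxyl are cis to each other and trans to the cyclobutane, so the C7 methyl points into the cleft between the rings; the C1 tiglate sits on the convex face of ring C, cis to the C3 methyl and O10. Sensitive groups are the butenolide (a Michael acceptor with a tertiary allylic C9–O bond), the allylic tiglate, and two acetates beside a free tertiary alcohol (acyl migration). The difficulty lies in the syn ring fusion (an intermolecular enone–alkene photocycloaddition would give the anti arrangement), the two contiguous quaternary centres, the inward C7 methyl, and four oxygens to be told apart. The strategy rests on one feature: C13 is the α‑carbon of C1 when C1 is a ketone, C12 is the α‑carbon of the lactone carbonyl C11, and both carbonyl units already hang from C9, so the C12=C13 bond is the junction of two enol‑type carbons held together by the C9–O10 ester.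

## Retrosynthetic reasoning

**22 ⇒ 21 ⇒ 20.** The two acetates are removed first. They would not survive the enolate, hydride and fluoride chemistry, and the triol 21 offers only one primary and one secondary hydroxyl besides the unreactive tertiary C7–OH. 21 comes from the tris‑silyl ether 20 by a single fluoride treatment.

**20 ⇒ 18 + 19.** The C1–O ester bond is cut. The forward step must invert C1, because reduction of the ketone 17 is expected to place the hydroxyl of 18 on the concave face; a displacement with the carboxylate of 19 from the open convex face corrects this and installs the tiglate in one operation.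

**18 ⇒ 17 ⇒ 16.** The C1 alcohol is traced to the ketone, and the C12=C13 double bond to the saturated keto lactone 16. Reduction is placed after dehydrogenation because the planar C13 of 17 clears the convex face of C1, whereas in 16 the C12 substituent would shield it. Dehydrogenation of the C1 ketone can only give C12=C13, since the other α‑carbon (C2) is next to the quaternary C3.

**16 ⇒ 14 (through 15).** The C12–C13 bond is cut. Both carbons are α to a carbonyl and are already joined through C9–O10, so the forward step is an intramolecular oxidative union of the two enol derivatives in 15. It closes the five‑membered lactone and needs no polarity inversion at either carbon. Cutting C9–O10 instead would leave an intermolecular coupling and a hindered tertiary lactonisation.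

**14 ⇒ 13 ⇒ 10 + 11.** The C1 ketone is masked as the exocyclic methylene of 13, and the C9–O10 ester bond is cut to the tertiary alcohol 10 and the acid 11. Acylating before the ketone is unveiled avoids a free β‑hydroxy ketone that could open by retro‑aldol cleavage.

**10 ⇒ 9.** The C9–C13 bond is cut. An allylsilane arm on C3 adding to the C9 cyclobutanone closes ring C; because the arm is tethered on the endo face, this step alone fixes C9 and forces rings A and C onto the same face.

**9 ⇒ 8 ⇒ 5 + 7 (7 from 6).** The two C3 substituents are removed. C3 is the only enolisable position of the cyclobutanone 5, and the second electrophile enters from the convex face, so introducing the arm first and the methyl second gives the required quaternary centre.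

**5 ⇒ 4 ⇒ 3.** The cyclobutane bonds C3–C4 and C8–C9 are cut as a ketene–alkene [2+2] on the ring A alkene of 3. This sets C4 and C8 and puts the carbonyl where ring C will be closed.

**3 ⇒ 2 ⇒ 1.** The C7–methyl bond is cut. Addition of a methyl nucleophile to the enone 1, anti to its silyloxy group, sets C7 relative to the purchased C5 centre.

## Alternatives that were turned down

**Alternative 1:** Disconnection of C8–C9 by a photochemical 1,3‑acyl shift. Direct irradiation of the bridged β,γ‑unsaturated ketone A1 would cleave C9–C6 and rebond the acyl carbon at C8, giving the cyclobutanone A2 fused to a C6=C7 cyclopentene.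
- For: the position of the cyclobutanone carbonyl follows from the migration itself, and the quaternary C3 is already present with its methyl exo. On both points it is stronger than the steric control that steps 3 and 7 of the chosen route rely on.
- Against: the shift is reversible and competes with decarbonylation and the triplet rearrangement. A2 has no C7 carbinol, and turning the C6=C7 alkene into C7(Me)(OH) puts the methyl on the concave face against the steric bias. The C3 arm of A2 is one carbon short of ring C, and the lactone is still to be built.
- Comparison: the chosen route buys C5, sets C7 on a monocyclic ring where the selectivity is dependable, and makes lactone and C12–C13 bond in one step; Alternative 1 would need many more steps after A2.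

**Alternative 2:** Disconnection of C2–C3 and C4–C5 by a radical cascade. The C2 radical generated from the iodide A3 would add to C3 of the cyclobutene, and the resulting C4 radical would add to the nitrile to give, after hydrolysis, the tetracyclic ketone A4.
- For: it forms two rings, two C–C bonds and two stereocentres in one operation with the butenolide already in place, which is more than the chosen key step builds. Both tethers enforce the syn fusion, as reliably as the allylsilane closure in step 8.
- Against: A3 is itself a demanding target (a quaternary spiro carbon on a cyclobutene with a cis arm, and two stereocentres in open chains). Addition of a cyclobutyl radical to a nitrile is slow next to hydrogen transfer from tin hydride. The C5 ketone of A4 would be reduced from the convex face to the wrong epimer and need inversion.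
- Comparison: the chosen route gives up cascade economy but reaches its key precursor 14 in ten steps from commercial 1 with C5 purchased and C7 set early, and it avoids stoichiometric tin.

**Alternative 3:** Disconnection of C4–C8 by a Wolff ring contraction. Photolysis of the diquinane diazoketone A5 in methanol would move C4 from C7 to C8 and trap the ketene as the ester A6.
- For: the contraction is a dependable way to a substituted cyclobutane and the migrating carbon keeps its configuration, so the four‑membered ring raises no regiochemical or facial question. That is stronger than step 3 of the chosen route.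
- Against: A6 carries only one‑carbon stubs where ring A should be, so C6 and the C5 and C7 centres (with the inward methyl) must be made late on the concave face. Its ring C oxygen is on C13, not C1, so butenolide formation and C1 oxygenation need a later olefination and allylic oxidation. A5 needs diazo transfer to a hindered ketone.
- Comparison: the chosen strategy keeps C1 at the ketone level from which both the C12–C13 bond and the C1 stereocentre follow, and is far shorter.

Key step: step 11

Remark on the chemistry: C12 of 16 is drawn with the silyloxymethyl group on the exo face of the lactone (trans to C1); its epimer would serve equally, because step 12 removes the C12 and C13 centres.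

## Route

Step 1
Reactants: 1 (S)-4-(tert-butyldimethylsilyloxy)cyclopent-2-en-1-one
Product: 2 (1R,4S)-4-(tert-butyldimethylsilyloxy)-1-methylcyclopent-2-en-1-ol
Conditions: MeLi, Et2O, −78 °C; H2O
Reagents that add atoms: methyllithium, [Li]C
Why: 1,2-Addition of a hard methyl nucleophile to the enone carbonyl. The methyl group should enter anti to the silyloxy group, so the new tertiary hydroxyl (C7) is cis to the C5 oxygen, as in the target.

Step 2
Reactants: 2 (1R,4S)-4-(tert-butyldimethylsilyloxy)-1-methylcyclopent-2-en-1-ol
Product: 3 triethylsilyl ether of 2 (C5 OTBS and C7 OTES cis)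
Conditions: Et3SiOTf, 2,6-lutidine, CH2Cl2, −78 → 0 °C
Reagents that add atoms: triethylsilyl trifluoromethanesulfonate, CC[Si](CC)(CC)OS(=O)(=O)C(F)(F)F
Why: Silyl triflate with a hindered base silylates tertiary alcohols. The triethylsilyl ether tolerates amide bases and falls together with the other silyl groups in step 15.

Step 3
Reactants: 3 triethylsilyl ether of 2
Product: 4 7,7-dichloro-2-(tert-butyldimethylsilyloxy)-4-methyl-4-(triethylsilyloxy)-cis-bicyclo[3.2.0]heptan-6-one (C9=O on C8, CCl2 on C4; four-membered ring trans to both silyloxy groups)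
Conditions: Cl3CCOCl, Zn–Cu couple, DME, Et2O, ultrasound, 20 °C
Reagents that add atoms: trichloroacetyl chloride (as dichloroketene), ClC(Cl)(Cl)C(Cl)=O
Why: Thermal [2+2] cycloaddition of dichloroketene to an unactivated cis-alkene; it sets C4 and C8 (cis fusion). The ketene should approach the face opposite both silyloxy groups, i.e. syn to the C7 methyl. Its unsubstituted carbonyl carbon should bond to C8 beside the quaternary C7, leaving the bulky CCl2 end on the less hindered C4.

Step 4
Reactants: 4 dichlorocyclobutanone
Product: 5 2-(tert-butyldimethylsilyloxy)-4-methyl-4-(triethylsilyloxy)-cis-bicyclo[3.2.0]heptan-6-one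
Conditions: Zn, NH4Cl, MeOH, rt
Reagents that add atoms: none
Why: Zinc reduction of both α-chlorine atoms under buffered protic conditions, the usual follow-up to a dichloroketene cycloaddition; no stereocentre is touched and the silyl ethers are spared.

Step 5
Reactants: 6 2-(chloromethyl)-3-(trimethylsilyl)prop-1-ene
Product: 7 2-(iodomethyl)-3-(trimethylsilyl)prop-1-ene
Conditions: NaI, acetone, rt, dark
Reagents that add atoms: sodium iodide, [Na+].[I-]
Why: Finkelstein exchange gives the allylic iodide, which alkylates a cyclobutanone enolate at low temperature.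

Step 6
Reactants: 5 bicyclic cyclobutanone; 7 2-(iodomethyl)-3-(trimethylsilyl)prop-1-ene
Product: 8 5 carrying an exo 2-[(trimethylsilyl)methyl]prop-2-enyl group on C3
Conditions: LiN(iPr)2, THF, −78 °C; then 7, −78 → −30 °C
Reagents that add atoms: none
Why: Enolate alkylation at C3, the only enolisable α-position (an enolate toward the ring-fusion carbon C8 would be a strained fused cyclobutene). The C3 configuration formed here does not matter, because step 7 re-enolises this centre.

Step 7
Reactants: 8 C3-monoalkylated cyclobutanone
Product: 9 5 carrying at C3 an exo methyl and an endo 2-[(trimethylsilyl)methyl]prop-2-enyl group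
Conditions: LiN(iPr)2, THF, −78 → −40 °C; MeI, DMPU, → −20 °C
Reagents that add atoms: iodomethane, CI
Why: Second enolate alkylation; methyl iodide should attack the planar C3 from the convex face of the bicyclo[3.2.0]heptanone. This sets C3 with methyl exo and the allylsilane arm endo, on the side of ring A.

Step 8
Reactants: 9 C3-quaternary cyclobutanone
Product: 10 tricyclic C9 alcohol with C1 exocyclic methylene (rings A and C syn; C3 methyl and C9 hydroxyl on the opposite face)
Conditions: EtAlCl2, CH2Cl2, −78 → −20 °C; aq. potassium sodium tartrate
Reagents that add atoms: none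
Why: Intramolecular Hosomi–Sakurai allylation (methylenecyclopentane annulation): the terminal alkene carbon of the allylsilane adds to the Lewis acid-activated cyclobutanone, forming C9–C13 and ring C. The arm is tethered on the endo face, so C9 is set with its oxygen exo and the syn ring fusion is enforced; release of cyclobutanone carbonyl strain helps.

Step 9
Reactants: 10 tricyclic C9 alcohol; 11 3-(tert-butyldimethylsilyloxy)propanoic acid
Product: 13 tricyclic C9 3-(tert-butyldimethylsilyloxy)propanoate, via 3-(tert-butyldimethylsilyloxy)propanoyl chloride 12 (not isolated)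
Conditions: 11, 1-chloro-N,N,2-trimethylprop-1-en-1-amine, CH2Cl2, 0 °C → rt; then 10, n-BuLi, THF, −78 °C; add 12, → 0 °C
Reagents that add atoms: none
Why: Acylation of a hindered tertiary alkoxide with an acid chloride made under neutral conditions, which spares the silyl ethers; no stereocentre is affected.

Step 10
Reactants: 13 tricyclic C9 ester
Product: 14 tricyclic C1 ketone C9 3-(tert-butyldimethylsilyloxy)propanoate
Conditions: O3, CH2Cl2, −78 °C; PPh3, → rt
Reagents that add atoms: ozone, [O-][O+]=O
Why: Ozonolysis of the only alkene gives the C1 ketone. The neutral reductive work-up avoids β-elimination of the C9 acyloxy group.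

Step 11
Reactants: 14 tricyclic C1 ketone C9 ester
Product: 16 tetracyclic keto lactone saturated at C12–C13, via bis(trimethylsilyl) enol ether 15 (not isolated)
Conditions: LiN(iPr)2 (2.5 equiv), Me3SiCl (5 equiv, present from the start), THF, −78 °C; concentrate, pentane, filter; then divided cell, reticulated vitreous carbon anode, Pt cathode, 0.1 M LiClO4 in MeCN/CH2Cl2, 2,6-lutidine, AcOH in the catholyte, constant current, 2.2 F/mol, 0 °C
Reagents that add atoms: none
Why: Double enolisation with internal silyl quench gives 15, in which the ketone is a silyl enol ether toward C13 and the ester a ketene silyl acetal (esters of tertiary alcohols silylate on oxygen). The anode removes one electron from the ketene acetal, the more electron-rich π system, and the C12 terminus of the radical cation adds to C13 of the neighbouring enol ether. The α-silyloxy radical left at C1 is oxidised further, and loss of both trimethylsilyl groups to the lutidine/perchlorate medium leaves the ketone and the lactone. The closest known reaction type is the oxidative (anodic or chemical) coupling of two enol ethers or silyl enol ethers to a 1,4-dicarbonyl compound. The lactone ring closes in the 5-exo-trig mode. At C13 the new bond must come from the face carrying O10, which gives the cis-fused lactone with H13 on the cyclobutane side; C12 is set in the cyclisation with its substituent expected exo, and both centres are erased in step 12. The step needs enolisation toward C13 rather than C2: the C13 hydrogens are acidified by the β-acyloxy group, the ester carbonyl can hold the lithium amide next to them, and C2 lies beside the methyl-bearing quaternary C3. The low temperature, the internal quench and the strain of a C9=C13 alkene guard against loss of the C9 carboxylate.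

Step 12
Reactants: 16 tetracyclic keto lactone
Product: 17 butenolide ketone (C12=C13, C1=O)
Conditions: IBX, DMSO/fluorobenzene, 70 °C
Reagents that add atoms: none
Why: IBX dehydrogenation of a ketone through its enol. C13 is the only α-carbon with a β-hydrogen (C3 is quaternary), and the new double bond is conjugated with both carbonyls, so the C12 and C13 centres disappear.

Step 13
Reactants: 17 butenolide ketone
Product: 18 C1 alcohol with the hydroxyl on the concave face (C1 epimer of the target configuration)
Conditions: NaBH4, CeCl3·7H2O, MeOH/CH2Cl2, −78 °C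
Reagents that add atoms: none
Why: Luche 1,2-reduction of the enone carbonyl. Hydride should reach C1 from the convex face of ring C, away from the cyclobutane and ring A, which sets C1 with the hydroxyl cis to the cyclobutane.

Step 14
Reactants: 18 C1 alcohol; 19 tiglic acid
Product: 20 C1 tiglate with C5 OTBS, C7 OTES and primary OTBS
Conditions: 19, PPh3, DIAD, toluene, 0 °C → rt
Reagents that add atoms: none
Why: Mitsunobu esterification: the carboxylate displaces the alkoxyphosphonium group in an SN2 step from the open convex face, inverting C1 to the target configuration. The (E)-alkene of the tiglate is not at risk under these neutral conditions.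

Step 15
Reactants: 20 C1 tiglate tris-silyl ether
Product: 21 triol with free C5, C7 and primary hydroxyls
Conditions: HF·pyridine, pyridine, THF, 0 °C → rt
Reagents that add atoms: none
Why: Buffered fluoride cleaves all three silyl ethers while leaving the butenolide and the allylic tiglate intact; the mildly acidic medium disfavours acyl migration.

Step 16
Reactants: 21 triol
Product: 22 target compound CNP0210373.1
Conditions: Ac2O, pyridine, DMAP (cat.), CH2Cl2, 0 °C
Reagents that add atoms: acetic anhydride, CC(=O)OC(C)=O
Why: Acetylation of the primary and the secondary hydroxyl; the tertiary C7 hydroxyl is too hindered to react under these conditions.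

## Compound list

1 | (S)-4-(tert-butyldimethylsilyloxy)cyclopent-2-en-1-one | O=C1C=C[C@@H](O[Si](C)(C)C(C)(C)C)C1 | starting material
2 | (1R,4S)-4-(tert-butyldimethylsilyloxy)-1-methylcyclopent-2-en-1-ol (OH cis to OTBS) | C1=C[C@](C)(O)C[C@@H]1O[Si](C)(C)C(C)(C)C | intermediate
3 | triethylsilyl ether of 2 (ring A cyclopentene, C5 OTBS and C7 OTES cis) | C1=C[C@](C)(O[Si](CC)(CC)CC)C[C@@H]1O[Si](C)(C)C(C)(C)C | intermediate
4 | 7,7-dichloro-2-(tert-butyldimethylsilyloxy)-4-methyl-4-(triethylsilyloxy)-cis-bicyclo[3.2.0]heptan-6-one, four-membered ring trans to both silyloxy groups | O=C1[C@H]2[C@](C)(O[Si](CC)(CC)CC)C[C@H](O[Si](C)(C)C(C)(C)C)[C@H]2C1(Cl)Cl | intermediate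
5 | 2-(tert-butyldimethylsilyloxy)-4-methyl-4-(triethylsilyloxy)-cis-bicyclo[3.2.0]heptan-6-one (configuration as 4) | O=C1[C@H]2[C@](C)(O[Si](CC)(CC)CC)C[C@H](O[Si](C)(C)C(C)(C)C)[C@H]2C1 | intermediate
6 | 2-(chloromethyl)-3-(trimethylsilyl)prop-1-ene | C=C(CCl)C[Si](C)(C)C | starting material
7 | 2-(iodomethyl)-3-(trimethylsilyl)prop-1-ene | C=C(CI)C[Si](C)(C)C | intermediate
8 | 5 with an exo 2-[(trimethylsilyl)methyl]prop-2-enyl group on C3 (bicyclic C7) | O=C1[C@H]2[C@](C)(O[Si](CC)(CC)CC)C[C@H](O[Si](C)(C)C(C)(C)C)[C@H]2[C@@H]1CC(=C)C[Si](C)(C)C | intermediate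
9 | 5 with exo methyl and endo 2-[(trimethylsilyl)methyl]prop-2-enyl on C3 | O=C1[C@H]2[C@](C)(O[Si](CC)(CC)CC)C[C@H](O[Si](C)(C)C(C)(C)C)[C@H]2[C@@]1(C)CC(=C)C[Si](C)(C)C | intermediate
10 | tricyclic C9 alcohol, C1 exocyclic methylene, rings A and C syn, C5 OTBS, C7 OTES | C=C1C[C@]2(C)[C@@H]3[C@@H](O[Si](C)(C)C(C)(C)C)C[C@@](C)(O[Si](CC)(CC)CC)[C@@H]3[C@@]2(C1)O | intermediate
11 | 3-(tert-butyldimethylsilyloxy)propanoic acid | OC(=O)CCO[Si](C)(C)C(C)(C)C | starting material
12 | 3-(tert-butyldimethylsilyloxy)propanoyl chloride | ClC(=O)CCO[Si](C)(C)C(C)(C)C | intermediate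
13 | C9 3-(tert-butyldimethylsilyloxy)propanoate of 10 | C=C1C[C@]2(C)[C@@H]3[C@@H](O[Si](C)(C)C(C)(C)C)C[C@@](C)(O[Si](CC)(CC)CC)[C@@H]3[C@@]2(C1)OC(=O)CCO[Si](C)(C)C(C)(C)C | intermediate
14 | tricyclic C1 ketone C9 3-(tert-butyldimethylsilyloxy)propanoate | O=C1C[C@]2(C)[C@@H]3[C@@H](O[Si](C)(C)C(C)(C)C)C[C@@](C)(O[Si](CC)(CC)CC)[C@@H]3[C@@]2(C1)OC(=O)CCO[Si](C)(C)C(C)(C)C | intermediate
15 | bis(trimethylsilyl) derivative of 14: C1(OSiMe3)=C13 enol ether and C11(OSiMe3)=C12 ketene acetal | C[Si](C)(C)OC=1C[C@]2(C)[C@@H]3[C@@H](O[Si](C)(C)C(C)(C)C)C[C@@](C)(O[Si](CC)(CC)CC)[C@@H]3[C@@]2(C=1)OC(O[Si](C)(C)C)=CCO[Si](C)(C)C(C)(C)C | intermediate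
16 | tetracyclic keto lactone saturated at C12–C13 (lactone cis-fused, H13 on the cyclobutane side, CH2OTBS trans to C1) | O=C1C[C@]2(C)[C@@H]3[C@@H](O[Si](C)(C)C(C)(C)C)C[C@@](C)(O[Si](CC)(CC)CC)[C@@H]3[C@@]24OC(=O)[C@H](CO[Si](C)(C)C(C)(C)C)[C@@H]14 | intermediate
17 | butenolide ketone (C12=C13, C1=O) | O=C1C[C@]2(C)[C@@H]3[C@@H](O[Si](C)(C)C(C)(C)C)C[C@@](C)(O[Si](CC)(CC)CC)[C@@H]3[C@@]23OC(=O)C(CO[Si](C)(C)C(C)(C)C)=C13 | intermediate
18 | C1 alcohol of 17, hydroxyl on the concave face (cis to the cyclobutane) | O[C@@H]1C[C@]2(C)[C@@H]3[C@@H](O[Si](C)(C)C(C)(C)C)C[C@@](C)(O[Si](CC)(CC)CC)[C@@H]3[C@@]23OC(=O)C(CO[Si](C)(C)C(C)(C)C)=C13 | intermediate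
19 | tiglic acid, (E)-2-methylbut-2-enoic acid | C/C=C(\C)C(=O)O | starting material
20 | C1 tiglate (target configuration at C1), C5 OTBS, C7 OTES, primary OTBS | C/C=C(\C)C(=O)O[C@H]1C[C@]2(C)[C@@H]3[C@@H](O[Si](C)(C)C(C)(C)C)C[C@@](C)(O[Si](CC)(CC)CC)[C@@H]3[C@@]23OC(=O)C(CO[Si](C)(C)C(C)(C)C)=C13 | intermediate
21 | C1 tiglate triol (free C5, C7 and primary hydroxyls) | C/C=C(\C)C(=O)O[C@H]1C[C@]2(C)[C@@H]3[C@@H](O)C[C@@](C)(O)[C@@H]3[C@@]23OC(=O)C(CO)=C13 | intermediate
22 | CNP0210373.1 | C/C=C(\C)C(=O)O[C@H]1C[C@]2(C)[C@@H]3[C@@H](OC(C)=O)C[C@@](C)(O)[C@@H]3[C@@]23OC(=O)C(COC(C)=O)=C13 | target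

## Step count and least certain steps

Total: 16 steps. Longest linear sequence: 15 steps (steps 1–4 and 6–16; step 5 is a one-step branch).

**Step 11 (key step).**
- Most likely failure: loss of regiocontrol in the enolisation. Deprotonation at C2 instead of C13 would send the radical cation into a bridged six-membered lactone, since both α-methylene groups sit beside quaternary carbons and differ only by the β-acyloxy group.
- Also possible: protodesilylation of the ketene acetal before it is oxidised, and elimination of the C9 carboxylate from a C13 enolate.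
- Fallback, from 13 to 17, replacing oxidative coupling by an aldol condensation:
 1. Deprotonation of 13 with KN(SiMe3)2 and oxidation with 2-(phenylsulfonyl)-3-phenyloxaziridine gives the α-hydroxy ester F1.
 2. Dess–Martin periodinane gives the α-keto ester F2.
 3. Ozonolysis as in step 10 gives the keto α-keto ester F3.
 4. With triethylamine the C13 enol adds to the C12 ketone to give the aldol lactone F4, which loses water to 17.
 The aldol is reversible, and only the C13 adduct can dehydrate into conjugation with both carbonyls, so the regiochemistry is corrected thermodynamically.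

**Step 3.**
- Most likely failure: sluggish cycloaddition to an alkene deactivated by two allylic silyloxy groups and flanked by a quaternary carbon, together with erosion of the C4/C8 regioselectivity, which rests on sterics alone.
- Also possible: zinc salts ionising the tertiary allylic silyl ether.
- Fallback, from 2 to 5, fixing the regiochemistry by enone polarity:
 1. Bu4NF gives (1R,4S)-1-methylcyclopent-2-ene-1,4-diol F5.
 2. MnO2 oxidises only the secondary allylic hydroxyl to (R)-4-hydroxy-4-methylcyclopent-2-en-1-one F6.
 3. Et3SiOTf gives the triethylsilyl ether F7.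
 4. Irradiation (350 nm) with 1,1-diethoxyethene gives the head-to-tail photoadduct F8, with the acetal carbon (C9) on the enone β-carbon (C8).
 5. Reduction of the C5 ketone under equilibrating conditions (Li, NH3) should give the exo alcohol F9.
 6. Silylation gives the tert-butyldimethylsilyl ether F10, and mild aqueous acid unmasks the cyclobutanone to return 5.

**Step 8.**
- Most likely failure: protodesilylation of the allylsilane outrunning a cyclisation that must form a bond on the concave face next to the C7 methyl.
- Also possible: Lewis acid cleavage of the tertiary triethylsilyl ether.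
- Fallback, from 5 to 10, replacing Lewis acid activation by a reductive allyl metal addition: alkylation of 5 with 3-chloro-2-(chloromethyl)prop-1-ene gives the allylic chloride F11; exo-methylation as in step 7 gives F12; zinc in THF/aqueous NH4Cl (intramolecular Barbier reaction) closes ring C to 10.

**Step 12.**
- Most likely failure: slow enolisation toward the shielded C13–H, so that α-hydroxylation or oxidative loss of the triethylsilyl group competes with dehydrogenation.
- Fallback, from 16 to 17: Me3SiOTf and Et3N convert 16 into the bis(trimethylsilyloxy)diene F13, and DDQ oxidises this 1,4-dioxygenated diene by two electrons to 17.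

**Step 14.**
- Most likely failure: slow formation or displacement of the alkoxyphosphonium ion in the cleft, with elimination toward C2 taking over.
- Fallback, from 18 to 20: Tf2O and pyridine at −78 °C give the C1 triflate F14, a small leaving group, and caesium (E)-2-methylbut-2-enoate with 18-crown-6 in toluene displaces it with inversion to give 20.

## Further compounds

F1 | step 11 | α-hydroxy ester of 13 (hydroxyl on C12, configuration not controlled) | C=C1C[C@]2(C)[C@@H]3[C@@H](O[Si](C)(C)C(C)(C)C)C[C@@](C)(O[Si](CC)(CC)CC)[C@@H]3[C@@]2(C1)OC(=O)C(O)CO[Si](C)(C)C(C)(C)C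
F2 | step 11 | α-keto ester (C12 ketone) with C1 methylene | C=C1C[C@]2(C)[C@@H]3[C@@H](O[Si](C)(C)C(C)(C)C)C[C@@](C)(O[Si](CC)(CC)CC)[C@@H]3[C@@]2(C1)OC(=O)C(=O)CO[Si](C)(C)C(C)(C)C
F3 | step 11 | C1 ketone α-keto ester | O=C1C[C@]2(C)[C@@H]3[C@@H](O[Si](C)(C)C(C)(C)C)C[C@@](C)(O[Si](CC)(CC)CC)[C@@H]3[C@@]2(C1)OC(=O)C(=O)CO[Si](C)(C)C(C)(C)C
F4 | step 11 | aldol lactone with tertiary hydroxyl on C12 (C12 configuration not controlled) | O=C1C[C@]2(C)[C@@H]3[C@@H](O[Si](C)(C)C(C)(C)C)C[C@@](C)(O[Si](CC)(CC)CC)[C@@H]3[C@@]24OC(=O)C(O)(CO[Si](C)(C)C(C)(C)C)[C@@H]14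
F5 | step 3 | (1R,4S)-1-methylcyclopent-2-ene-1,4-diol | C1=C[C@](C)(O)C[C@@H]1O
F6 | step 3 | (R)-4-hydroxy-4-methylcyclopent-2-en-1-one | O=C1C=C[C@](C)(O)C1
F7 | step 3 | (R)-4-methyl-4-(triethylsilyloxy)cyclopent-2-en-1-one | O=C1C=C[C@](C)(O[Si](CC)(CC)CC)C1
F8 | step 3 | 6,6-diethoxy-4-methyl-4-(triethylsilyloxy)-cis-bicyclo[3.2.0]heptan-2-one, cyclobutane trans to the silyloxy group | O=C1C[C@@](C)(O[Si](CC)(CC)CC)[C@H]2[C@@H]1CC2(OCC)OCC
F9 | step 3 | exo C5 alcohol of F8 (hydroxyl cis to the silyloxy group) | O[C@H]1C[C@@](C)(O[Si](CC)(CC)CC)[C@H]2[C@@H]1CC2(OCC)OCC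
F10 | step 3 | tert-butyldimethylsilyl ether of F9 | CC(C)(C)[Si](C)(C)O[C@H]1C[C@@](C)(O[Si](CC)(CC)CC)[C@H]2[C@@H]1CC2(OCC)OCC
F11 | step 8 | 5 with an exo 2-(chloromethyl)prop-2-enyl group on C3 | O=C1[C@H]2[C@](C)(O[Si](CC)(CC)CC)C[C@H](O[Si](C)(C)C(C)(C)C)[C@H]2[C@@H]1CC(=C)CCl
F12 | step 8 | 5 with exo methyl and endo 2-(chloromethyl)prop-2-enyl on C3 | O=C1[C@H]2[C@](C)(O[Si](CC)(CC)CC)C[C@H](O[Si](C)(C)C(C)(C)C)[C@H]2[C@@]1(C)CC(=C)CCl
F13 | step 12 | bis(trimethylsilyloxy)diene of 16 (C1(OSiMe3)=C13–C12=C11(OSiMe3)) | C[Si](C)(C)OC=1C[C@]2(C)[C@@H]3[C@@H](O[Si](C)(C)C(C)(C)C)C[C@@](C)(O[Si](CC)(CC)CC)[C@@H]3[C@@]23OC(O[Si](C)(C)C)=C(CO[Si](C)(C)C(C)(C)C)C3=1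
F14 | step 14 | C1 trifluoromethanesulfonate of 18 | FC(F)(F)S(=O)(=O)O[C@@H]1C[C@]2(C)[C@@H]3[C@@H](O[Si](C)(C)C(C)(C)C)C[C@@](C)(O[Si](CC)(CC)CC)[C@@H]3[C@@]23OC(=O)C(CO[Si](C)(C)C(C)(C)C)=C13
A1 | alternative 1 | methyl 2-(7-tert-butoxy-3-methyl-2-oxobicyclo[2.2.1]hept-5-en-3-yl)acetate | COC(=O)C[C@@]1(C)C(=O)[C@@H]2C=C[C@H]1[C@H]2OC(C)(C)C
A2 | alternative 1 | methyl 2-(2-tert-butoxy-7-methyl-6-oxobicyclo[3.2.0]hept-3-en-7-yl)acetate | COC(=O)C[C@]2(C)[C@@H]3[C@@H](OC(C)(C)C)C=C[C@@H]3C2=O
A3 | alternative 2 | spiro-butenolide cyclobutene with the C1(OTBS)–C2 iodide arm on C13 and the C7(Me)(OTMS)–C6–C5 nitrile arm on C8 | CC(C)(C)[Si](C)(C)O[C@@H](CI)C1=C(COC(C)=O)C(=O)O[C@]12C(C)=C[C@@H]2[C@](C)(O[Si](C)(C)C)CC#N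
A4 | alternative 2 | tetracyclic C5 ketone with C1 OTBS, C7 OTMS and the acetoxymethyl butenolide | CC(C)(C)[Si](C)(C)O[C@H]1C[C@]2(C)[C@@H]3C(=O)C[C@@](C)(O[Si](C)(C)C)[C@@H]3[C@@]23OC(=O)C(COC(C)=O)=C13
A5 | alternative 3 | diquinane α-diazoketone (C7 ketone, C8 diazo, C13 methyl enol ether, C9 OTES) | COC1=CC[C@]2(C)[C@H](CO[Si](C)(C)C(C)(C)C)C(=O)C(=[N+]=[N-])[C@]12O[Si](CC)(CC)CC
A6 | alternative 3 | ring C cyclobutane with cis CH2OTBS (on C4) and CO2Me (on C8) arms | COC1=CC[C@]2(C)[C@H](CO[Si](C)(C)C(C)(C)C)[C@H](C(=O)OC)[C@]12O[Si](CC)(CC)CC
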